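**Retrosynthetic overview**
1. Last cut: the C4–O ester bond, giving 4-hydroxy-3-(2-methylbut-3-en-2-yl)-6-phenyl-2H-pyran-2-one and 3-hydroxy-3-methylbutanoic acid, whose tertiary hydroxyl is masked as a triethylsilyl ether.
2. Central cut: the bond between the phenyl ring and pyranone C6. The route rests on the C6–H bond of the 2-pyranone ring, the carbon next to ring oxygen O1. With C3 blocked by the quaternary carbon of the 2-methylbut-3-en-2-yl group and O4 silylated, this C–H is zincated and coupled with iodobenzene.
3. The 6-unsubstituted pyranone is opened at O1–C2 (lactone) and C5–C6 (formyl carbon) to methyl 2-acetyl-3,3-dimethylpent-4-enoate, made by C-acetylation of methyl 3,3-dimethylpent-4-enoate, which already holds the quaternary carbon and the vinyl group.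
4. Ring order: the pyranone is the only ring built (step 3); the phenyl ring is bought and attached afterwards (step 5). The target has no stereocentre.

Key step: step 5

Remark on the chemistry: compounds 3 and 5 carry one stereocentre (C2 of the ester chain) and are used as racemates; it becomes sp2 in pyranone 6.

**Step 1**
Reactants: 1 methyl 3,3-dimethylpent-4-enoate
Product: 3 methyl 2-acetyl-3,3-dimethylpent-4-enoate (racemic), via lithium ester enolate 2 (not isolated)
Conditions: 1 (2.0 equiv), LiN(iPr)2 (commercial solution, 2.05 equiv), THF, −78 °C; AcCl (1.0 equiv), −78 → −40 °C; aq. NH4Cl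
Reagents that add atoms: acetyl chloride, CC(Cl)=O
Why: Crossed Claisen acylation of a preformed lithium ester enolate with an acid chloride, in which the second equivalent of enolate 2 deprotonates the more acidic β-keto ester as it forms (and is recovered as 1), so that double acylation at the neopentyl α-carbon is suppressed.

**Step 2**
Reactants: 3 methyl 2-acetyl-3,3-dimethylpent-4-enoate
Product: 5 methyl (4Z)-5-hydroxy-2-(2-methylbut-3-en-2-yl)-3-oxopent-4-enoate (enol form of the 3,5-dioxo ester, racemic), via dilithium dienolate 4 (not isolated)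
Conditions: LiN(iPr)2 (3.2 equiv), THF, −78 → 0 °C; HCO2Me (1.5 equiv), −78 → 0 °C; cold 1 M HCl
Reagents that add atoms: methyl formate, COC=O
Why: Claisen formylation of a β-keto ester dianion, in which the methyl-derived terminal carbon of 4 is the most nucleophilic site and attacks methyl formate, the extra equivalent of base absorbs the acidic formyl ketone, and acidic work-up should give the hydrogen-bonded (Z)-enol.

**Step 3**
Reactants: 5 methyl (4Z)-5-hydroxy-2-(2-methylbut-3-en-2-yl)-3-oxopent-4-enoate
Product: 6 4-hydroxy-3-(2-methylbut-3-en-2-yl)-2H-pyran-2-one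
Conditions: DBU (1.2 equiv), PhMe, 80 °C; cold 1 M HCl (brief)
Reagents that add atoms: none
Why: Base-mediated lactonisation, in which the (Z)-enolate oxygen of the formyl group attacks the methyl ester (6-exo-trig acyl substitution) and loss of methoxide with tautomerisation gives the aromatic 4-hydroxy-2-pyranone, removing the C2 stereocentre.

**Step 4**
Reactants: 6 4-hydroxy-3-(2-methylbut-3-en-2-yl)-2H-pyran-2-one
Product: 7 3-(2-methylbut-3-en-2-yl)-4-(triisopropylsilyloxy)-2H-pyran-2-one
Conditions: iPr3SiOTf (1.2 equiv), Et3N (1.5 equiv), CH2Cl2, −78 → 0 °C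
Reagents that add atoms: triisopropylsilyl trifluoromethanesulfonate, CC(C)[Si](OS(=O)(=O)C(F)(F)F)(C(C)C)C(C)C
Why: O-Silylation of the acidic vinylogous acid with a silyl triflate should give the 2-pyranone silyl isomer as the thermodynamically preferred one, and any 2-silyloxy-4-pyranone isomer would carry the same C6–H next to O1 and converge on the same compound after step 6.

**Step 5**
Reactants: 7 3-(2-methylbut-3-en-2-yl)-4-(triisopropylsilyloxy)-2H-pyran-2-one; 8 iodobenzene
Product: 10 3-(2-methylbut-3-en-2-yl)-6-phenyl-4-(triisopropylsilyloxy)-2H-pyran-2-one, via pyran-6-ylzinc chloride 9 (not isolated)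
Conditions: TMPZnCl·LiCl (TMP = 2,2,6,6-tetramethylpiperidin-1-yl, commercial THF solution, 1.3 equiv), THF, 25 °C; then PhI (1.2 equiv), Pd(PPh3)4 (5 mol %), 50 °C
Reagents that add atoms: none
Why: Proposed new method: TMPZnCl·LiCl should remove the C6 proton of 7, the only ring C–H that is α to ring oxygen O1 of the electron-poor pyranone, giving zinc species 9, whose covalent C–Zn bond leaves the lactone carbonyl and the silyl enol ether untouched. Zerovalent palladium then inserts into the C–I bond of iodobenzene, 9 transmetalates to the phenylpalladium iodide, and reductive elimination forms the C6–phenyl bond (Negishi coupling). The closest known reaction type is the C2 zincation of chromones and 4-pyranones with TMP-zinc amide bases followed by Negishi arylation; the sequence has not been shown at C6 of a 2-pyranone. No ring is closed and no stereocentre is formed. The step needs metalation at C6 and not C5, and cross-coupling and not Heck addition to the vinyl group: C3 is blocked by the quaternary carbon, C5–H lies under the triisopropylsilyl group and lacks the inductive pull of O1, and transmetalation of the zinc species should be much faster than carbopalladation of a terminal alkene on a quaternary carbon.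

**Step 6**
Reactants: 10 3-(2-methylbut-3-en-2-yl)-6-phenyl-4-(triisopropylsilyloxy)-2H-pyran-2-one
Product: 11 4-hydroxy-3-(2-methylbut-3-en-2-yl)-6-phenyl-2H-pyran-2-one
Conditions: Bu4NF (1.1 equiv), AcOH (1.2 equiv), THF, 0 °C
Reagents that add atoms: none
Why: Fluoride attacks silicon of the vinylogous silyl ester and releases the stabilised pyranolate, which acetic acid protonates at once, so the lactone and the vinyl group should be untouched.

**Step 7**
Reactants: 12 3-hydroxy-3-methylbutanoic acid
Product: 14 3-methyl-3-(triethylsilyloxy)butanoic acid, via triethylsilyl 3-methyl-3-(triethylsilyloxy)butanoate 13 (not isolated)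
Conditions: Et3SiOTf (2.3 equiv), 2,6-lutidine (3 equiv), CH2Cl2, −78 → 0 °C; then THF–H2O, 25 °C; pH 4 work-up
Reagents that add atoms: triethylsilyl trifluoromethanesulfonate, CC[Si](CC)(CC)OS(=O)(=O)C(F)(F)F
Why: Silyl triflate silylation of both the tertiary alcohol and the acid, followed by hydrolysis of the silyl ester alone, which is far more labile to water than the hindered tertiary triethylsilyl ether.

**Step 8**
Reactants: 14 3-methyl-3-(triethylsilyloxy)butanoic acid; 11 4-hydroxy-3-(2-methylbut-3-en-2-yl)-6-phenyl-2H-pyran-2-one
Product: 16 3-(2-methylbut-3-en-2-yl)-2-oxo-6-phenyl-2H-pyran-4-yl 3-methyl-3-(triethylsilyloxy)butanoate, via 3-methyl-3-(triethylsilyloxy)butanoyl chloride 15 (not isolated)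
Conditions: 14 (1.5 equiv), 1-chloro-N,N,2-trimethylprop-1-en-1-amine (1.5 equiv), CH2Cl2, 0 → 25 °C; then 11, Et3N (2 equiv), DMAP (0.1 equiv), CH2Cl2, 0 → 25 °C
Reagents that add atoms: none
Why: The α-chloroenamine converts the acid into its chloride without HCl, which would cleave the silyl ether, and DMAP-catalysed acyl substitution at the pyranone 4-hydroxyl can only occur on oxygen because C3 carries the quaternary substituent.

**Step 9**
Reactants: 16 3-(2-methylbut-3-en-2-yl)-2-oxo-6-phenyl-2H-pyran-4-yl 3-methyl-3-(triethylsilyloxy)butanoate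
Product: 17 3-(2-methylbut-3-en-2-yl)-2-oxo-6-phenyl-2H-pyran-4-yl 3-hydroxy-3-methylbutanoate (target)
Conditions: HF·pyridine, pyridine, THF, 0 → 25 °C
Reagents that add atoms: none
Why: Buffered HF·pyridine cleaves the tertiary triethylsilyl ether through a pentacoordinate fluorosilicate without the basic conditions that would cleave or transfer the activated enol ester.

**Compound list**
1 | methyl 3,3-dimethylpent-4-enoate | C=CC(C)(C)CC(=O)OC | starting material
2 | lithium enolate of 1 (lithium 1-methoxy-3,3-dimethylpenta-1,4-dien-1-olate) | C=CC(C)(C)C=C(OC)O[Li] | intermediate (not isolated)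
3 | methyl 2-acetyl-3,3-dimethylpent-4-enoate (racemic) | C=CC(C)(C)C(C(C)=O)C(=O)OC | intermediate
4 | dilithium dienolate of 3 | C=CC(C)(C)C(C(=C)O[Li])=C(OC)O[Li] | intermediate (not isolated)
5 | methyl (4Z)-5-hydroxy-2-(2-methylbut-3-en-2-yl)-3-oxopent-4-enoate (racemic) | C=CC(C)(C)C(C(=O)OC)C(=O)/C=C\O | intermediate
6 | 4-hydroxy-3-(2-methylbut-3-en-2-yl)-2H-pyran-2-one | C=CC(C)(C)c1c(O)ccoc1=O | intermediate
7 | 3-(2-methylbut-3-en-2-yl)-4-(triisopropylsilyloxy)-2H-pyran-2-one | C=CC(C)(C)c1c(O[Si](C(C)C)(C(C)C)C(C)C)ccoc1=O | intermediate
8 | iodobenzene | Ic1ccccc1 | starting material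
9 | chloro[3-(2-methylbut-3-en-2-yl)-2-oxo-4-(triisopropylsilyloxy)-2H-pyran-6-yl]zinc (LiCl complex in THF) | C=CC(C)(C)c1c(O[Si](C(C)C)(C(C)C)C(C)C)cc([Zn]Cl)oc1=O | intermediate (not isolated)
10 | 3-(2-methylbut-3-en-2-yl)-6-phenyl-4-(triisopropylsilyloxy)-2H-pyran-2-one | C=CC(C)(C)c1c(O[Si](C(C)C)(C(C)C)C(C)C)cc(-c2ccccc2)oc1=O | intermediate
11 | 4-hydroxy-3-(2-methylbut-3-en-2-yl)-6-phenyl-2H-pyran-2-one | C=CC(C)(C)c1c(O)cc(-c2ccccc2)oc1=O | intermediate
12 | 3-hydroxy-3-methylbutanoic acid | CC(C)(O)CC(=O)O | starting material
13 | triethylsilyl 3-methyl-3-(triethylsilyloxy)butanoate | CC[Si](CC)(CC)OC(=O)CC(C)(C)O[Si](CC)(CC)CC | intermediate (not isolated)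
14 | 3-methyl-3-(triethylsilyloxy)butanoic acid | CC[Si](CC)(CC)OC(C)(C)CC(=O)O | intermediate
15 | 3-methyl-3-(triethylsilyloxy)butanoyl chloride | CC[Si](CC)(CC)OC(C)(C)CC(=O)Cl | intermediate (not isolated)
16 | 3-(2-methylbut-3-en-2-yl)-2-oxo-6-phenyl-2H-pyran-4-yl 3-methyl-3-(triethylsilyloxy)butanoate | C=CC(C)(C)c1c(OC(=O)CC(C)(C)O[Si](CC)(CC)CC)cc(-c2ccccc2)oc1=O | intermediate
17 | 3-(2-methylbut-3-en-2-yl)-2-oxo-6-phenyl-2H-pyran-4-yl 3-hydroxy-3-methylbutanoate (CNP0160044.0) | C=CC(C)(C)c1c(OC(=O)CC(C)(C)O)cc(-c2ccccc2)oc1=O | target

**Total step count:** 9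
**Longest linear sequence:** 8 steps (steps 1–6, 8 and 9); step 7 is the side-chain branch.

**Steps most likely to fail**

1. Step 5 (proposed new method). The base may be too weak to deprotonate C6–H fully, or may deprotonate C5–H, whose metal species can open the ring by β-elimination of O1. The phenylpalladium intermediate may also add to the vinyl group before transmetalation. Fallback (known chemistry): it sets out from 3 and returns at 11. Dienolate 4, generated as in step 2, is acylated with methyl benzoate (Claisen acylation of a β-keto ester dianion) to give methyl 2-(2-methylbut-3-en-2-yl)-3,5-dioxo-5-phenylpentanoate F1. DBU in toluene at 80 °C lactonises F1 to 11, so the phenyl group enters with the ring-forming carbon and steps 2–6 are bypassed.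

2. Step 2. Proton transfer from the newly formed formyl ketone to unreacted dienolate may stop the acylation part-way, and competing attack of the amide base on methyl formate may use up the electrophile. Fallback: it sets out from 1 and returns at 5. Enolate 2, generated as in step 1, is acylated with (E)-3-ethoxyprop-2-enoyl chloride to give methyl 2-[(2E)-3-ethoxyprop-2-enoyl]-3,3-dimethylpent-4-enoate F2, which brings in the formyl carbon as a masked enol ether without any dianion. Dilute HCl in THF at 25 °C hydrolyses the vinylogous ester of F2 to 5, which is taken on in step 3.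

3. Step 8. Acylation of the weakly nucleophilic enol oxygen, shielded by the neighbouring quaternary carbon, may be slow. Meanwhile the acid chloride may be consumed by ketene formation and loss of the β-silyloxy group, or the acyl group may end up on the lactone carbonyl oxygen. Fallback: it sets out from 10 and 14 and returns at 16. Acid 14 is converted with cyanuric fluoride and pyridine in CH2Cl2 into 3-methyl-3-(triethylsilyloxy)butanoyl fluoride F3. A catalytic amount of tetrabutylammonium difluorotriphenylsilicate in THF then triggers silyl–acyl exchange between silyl ether 10 and F3. The naked pyranolate released from silicon is acylated by the acyl fluoride and fluoride is regenerated, giving 16 without amine base and without step 6.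

**Further compounds**
F1 | step 5 | methyl 2-(2-methylbut-3-en-2-yl)-3,5-dioxo-5-phenylpentanoate | C=CC(C)(C)C(C(=O)OC)C(=O)CC(=O)c1ccccc1
F2 | step 2 | methyl 2-[(2E)-3-ethoxyprop-2-enoyl]-3,3-dimethylpent-4-enoate | C=CC(C)(C)C(C(=O)OC)C(=O)/C=C/OCC
F3 | step 8 | 3-methyl-3-(triethylsilyloxy)butanoyl fluoride | CC[Si](CC)(CC)OC(C)(C)CC(=O)F
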